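I started from amounts: how much solid reagent a flask holds against how much substrate it has to turn over.

- Friday's: left-handed substrate 20 mM; right-handed substrate 20 mM; solid reagent 60 mM; run made earlier
- flask: left-handed substrate 20 mM; solid reagent 40.0 mM; right-handed substrate 20 mM; time 5.0 d

Friday's run (percent of the left-handed substrate and right-handed substrate together charged)

| time / h | achiral form / % | left-handed product / % |
|---|---|---|
| 3.00 | 34 | 3 |
| 10.0 | 34 | 23 |
| 15.0 | 27 | 29 |
| 25.0 | 18 | 39 |
| 40.0 | 8 | 54 |

(readings scatter by 2 percentage points)

- partner is single-handed; left-handed substrate and right-handed substrate are mirror images of each other, charged as a racemate, each of them at the stated concentration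
- solid reagent is a solid; its amount is given per volume of the solution
- the earlier runs were read with a standard deviation of 2 percentage points
- at the start none of the solid reagent is in solution
- the handed part of partner does not stay in what it makes, so the products of the two hands are mirror images too

* the moment within 5.0 d at which there is most achiral form
* the amount of achiral form, in percent of the left-handed substrate and right-handed substrate together charged, at that time
* the first time at which achiral form reaches 26%, in the same percent, in d

Friday's run and the new flask looked nearly the same, differing in solid reagent and in the time followed. I treated the solid as the store of partner and assumed that each product molecule takes one partner and the achiral form none.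

cover = solid reagent charged / both substrates charged

new flask: 40.0 mM / 40.0 mM = 100%

Friday's run: 60 mM / 40.0 mM = 150%

I called this the cover, the share of the charge that the solid can pay into products. Friday's achiral form read 34% at 3.00 h and 34% at 10.0 h, so I read its peak as lying between those times, within the scatter of the readings. Left-handed product read 23% at that later time, and doubled as an allowance for the unread right-handed product it comes to 46.0%, less than the new flask's cover. So I expected the new flask to peak much as Friday's run did. I expected both to end in products, with 33.3% of the solid's charge spare in Friday's run and 0% in the new flask.

The forecast gave 37% at 0.27 d, with 26% reached at 0.09 d. It differed from my reckoning at the end: “leaving the achiral form stranded near 15%”.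

The new flask gave 37.5% at 0.240 d, and 26% at 0.0781 d.

    partner + left-handed substrate → left-handed product (k = 25.0 M⁻¹ h⁻¹)
    partner + right-handed substrate → right-handed product (k = 14.0 M⁻¹ h⁻¹)
    left-handed substrate ⇌ achiral form (K = 1.80, k = 0.210 h⁻¹)
    right-handed substrate ⇌ achiral form (K = 1.80, k = 0.210 h⁻¹)
    solid reagent ⇌ partner, rate k5*(cs5 - [partner]) while solid is left; crystals form when [partner] > cs5 (solubility = 7.60 mM, k = 0.520 h⁻¹)

In the new flask, the step between right-handed substrate and achiral form, taken alone and both ways together, had a relaxation half-life of 0.0884 d, shorter than the 5.0 d allowed. The achiral form of the new flask stood at 1.27% at 5.00 d. At 50.0 d the two products of the new flask together stood at 99.8%, against its cover of 100%. In the neighbour with 10 mM of solid, the cover was 25.0%; at 5.00 d the solid reagent, the limiting reagent there, stood at 0%, partner at 0 mM, and the two products together at 25.0%.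

The earlier runs and the new flask stem from a simulated flask with constants of no real substance.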